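The cyclohexene carbons are numbered C1 (methyl) to C6; rings A, B and C are the aryl groups on C3, on the C4 ketone and on C5. The cyclohexene is closed last, at C4–C5. The step exploits two phenols of the target itself: the ortho-hydroxyl of ring A ties the C4 ketone into a temporary 4H-chromene, and the hydroxyls of ring C turn C5 into a quinone methide. Their intramolecular oxa-Diels–Alder reaction forms C4–C5 and sets C4 and C5 from C3 alone; base then reopens the ketal to the free ketone. The precursor is an open-chain heptaphenol with a sulfone on C5, assembled by a rhodium-catalysed asymmetric alkenyl addition.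

Key step: step 16

Remarks on the chemistry:
- Ring D is the 4-hydroxyphenyl ring of the chalcone. Ring E is the temporary pyran ring of the 4H-chromene. Ring F is the second pyran ring of the transient ketal.
- The sulfone-bearing carbon (the future C5) is carried as both configurations from 23 to 29, because it becomes trigonal in step 16; its SMILES carry no descriptor there.
- Ring E may equally close through the other ortho-hydroxyl of ring A. Both chromenes enforce the same ring fusion and both oxygens are released at the end, so only the one through the oxygen para to the acyl group is drawn.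

Step 1
Reactants: 1 1-(2,4-dihydroxyphenyl)ethanone
Product: 2 1-(2,4-dihydroxy-3-iodophenyl)ethanone
Conditions: I2, HIO3, EtOH/H2O, 35 °C
Reagents that add atoms: iodine, II; iodic acid, OI(=O)=O
Why: Electrophilic aromatic iodination should occur at the doubly activated position between the two hydroxyls, the only carbon ortho to both.

Step 2
Reactants: 2 1-(2,4-dihydroxy-3-iodophenyl)ethanone
Product: 3 1-[3-iodo-2,4-bis(methoxymethoxy)phenyl]ethanone
Conditions: NaH, MOMCl, DMF, 0 °C to rt
Reagents that add atoms: chloromethyl methyl ether, COCCl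
Why: O-Alkylation of both phenoxides (Williamson-type acetal formation) should give MOM ethers that tolerate bases, organometallics and palladium catalysis.

Step 3
Reactants: 3 1-[3-iodo-2,4-bis(methoxymethoxy)phenyl]ethanone; 4 3-methylbut-1-yne; 5 pinacolborane
Product: 7 1-[2,4-bis(methoxymethoxy)-3-[(E)-3-methylbut-1-enyl]phenyl]ethanone, via alkenyl pinacol boronate 6 (not isolated)
Conditions: 4, 5, Cp2Zr(H)Cl (5 mol%), Et3N (10 mol%), 60 °C; then 3, Pd(dppf)Cl2 (3 mol%), K3PO4, dioxane/H2O, 80 °C
Reagents that add atoms: none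
Why: Zirconium-catalysed syn-hydroboration of the terminal alkyne should give the (E)-alkenylboronate, which couples with the aryl iodide (Suzuki–Miyaura) with retention of alkene geometry.

Step 4
Reactants: 3 1-[3-iodo-2,4-bis(methoxymethoxy)phenyl]ethanone
Product: 8 3-acetyl-2,6-bis(methoxymethoxy)benzaldehyde
Conditions: Pd(OAc)2 (5 mol%), dppf, CO (3 bar), Et3SiH, Na2CO3, DMF, 80 °C
Reagents that add atoms: carbon monoxide, [C-]#[O+]
Why: Palladium-catalysed reductive carbonylation (formylation) of the aryl iodide proceeds by oxidative addition, CO insertion and hydride transfer from the silane to the acylpalladium; the methyl ketone and acetals should be inert.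

Step 5
Reactants: 7 1-[2,4-bis(methoxymethoxy)-3-[(E)-3-methylbut-1-enyl]phenyl]ethanone; 8 3-acetyl-2,6-bis(methoxymethoxy)benzaldehyde
Product: 12 (E)-3-[3-acetyl-2,6-bis(methoxymethoxy)phenyl]-1-[2,4-bis(methoxymethoxy)-3-[(E)-3-methylbut-1-enyl]phenyl]prop-2-en-1-one, via lithium enolate 9 (not isolated), via lithium aldolate 10 (not isolated), via aldol mesylate 11 (not isolated)
Conditions: LiN(SiMe3)2, THF, −78 °C; then 8, −78 °C; then MsCl, Et3N, −78 °C to rt
Reagents that add atoms: none
Why: Directed crossed aldol addition of the preformed lithium enolate to the aldehyde should be faster at −78 °C than proton exchange with the acetyl group of 8, and E1cB elimination of the mesylate should give the (E)-enone.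

Step 6
Reactants: 13 2,4-dihydroxybenzaldehyde
Product: 14 2,4-bis(methoxymethoxy)benzaldehyde
Conditions: NaH, MOMCl, DMF, 0 °C to rt
Reagents that add atoms: chloromethyl methyl ether, COCCl
Why: O-Alkylation of both phenoxides, as in step 2.

Step 7
Reactants: 14 2,4-bis(methoxymethoxy)benzaldehyde
Product: 15 [2,4-bis(methoxymethoxy)phenyl]methanol
Conditions: NaBH4, MeOH, 0 °C
Reagents that add atoms: none
Why: Hydride reduction of the aldehyde; the acetals are untouched.

Step 8
Reactants: 15 [2,4-bis(methoxymethoxy)phenyl]methanol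
Product: 17 2,4-bis(methoxymethoxy)-1-[(4-methylphenyl)sulfonylmethyl]benzene, via benzylic chloride 16 (not isolated)
Conditions: MsCl, Et3N, CH2Cl2, 0 °C; then sodium 4-methylbenzenesulfinate, Bu4NI (cat.), DMF, rt
Reagents that add atoms: sodium 4-methylbenzenesulfinate, [Na+].[O-]S(=O)c1ccc(C)cc1
Why: The electron-rich benzylic alcohol is activated as its chloride and S-alkylates the sulfinate; the sulfone is an acid-stable latent quinone methide and acidifies the benzylic carbon for the next C–C bond.

Step 9
Reactants: 18 prop-2-yn-1-ol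
Product: 20 (Z)-3-iodo-2-methylprop-2-en-1-ol, via alkenylmagnesium chelate 19 (not isolated)
Conditions: MeMgBr (2.5 equiv), CuI (10 mol%), THF, −10 °C to rt; then I2, −78 to 0 °C
Reagents that add atoms: methylmagnesium bromide, C[Mg]Br; iodine, II
Why: Copper-catalysed anti-carbomagnesiation of the propargylic alkoxide places methyl on the inner carbon and magnesium on the terminus, cis to the CH2O group in a five-membered chelate; iodinolysis with retention should give the (Z)-vinyl iodide.

Step 10
Reactants: 20 (Z)-3-iodo-2-methylprop-2-en-1-ol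
Product: 21 (Z)-3-bromo-1-iodo-2-methylprop-1-ene
Conditions: CBr4, PPh3, CH2Cl2, 0 °C
Reagents that add atoms: carbon tetrabromide, BrC(Br)(Br)Br
Why: Appel bromination of the primary allylic alcohol should proceed without touching the alkene geometry.

Step 11
Reactants: 17 2,4-bis(methoxymethoxy)-1-[(4-methylphenyl)sulfonylmethyl]benzene; 21 (Z)-3-bromo-1-iodo-2-methylprop-1-ene
Product: 23 1-[(Z)-4-iodo-3-methyl-1-(4-methylphenyl)sulfonylbut-3-enyl]-2,4-bis(methoxymethoxy)benzene (both configurations at the sulfone carbon), via lithiated sulfone 22 (not isolated)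
Conditions: n-BuLi, THF, −78 °C; then 21, −78 to −20 °C
Reagents that add atoms: none
Why: SN2 alkylation of the sulfone-stabilised benzylic carbanion by the allylic bromide; the vinyl iodide should be inert at low temperature.

Step 12
Reactants: 23 1-[(Z)-4-iodo-3-methyl-1-(4-methylphenyl)sulfonylbut-3-enyl]-2,4-bis(methoxymethoxy)benzene
Product: 24 2-[(Z)-4-[2,4-bis(methoxymethoxy)phenyl]-2-methyl-4-(4-methylphenyl)sulfonylbut-1-enyl]-4,4,5,5-tetramethyl-1,3,2-dioxaborolane
Conditions: bis(pinacolato)diboron, PdCl2(PPh3)2 (3 mol%), PPh3, KOPh, toluene, 50 °C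
Reagents that add atoms: bis(pinacolato)diboron, CC1(C)OB(OC1(C)C)B1OC(C)(C)C(C)(C)O1
Why: Miyaura borylation of the alkenyl iodide should proceed with retention of the Z geometry; the phenoxide base suppresses Heck-type and homocoupling pathways.

Step 13
Reactants: 12 (E)-3-[3-acetyl-2,6-bis(methoxymethoxy)phenyl]-1-[2,4-bis(methoxymethoxy)-3-[(E)-3-methylbut-1-enyl]phenyl]prop-2-en-1-one; 24 the (Z)-alkenyl pinacol boronate of step 12
Product: 25 (3R,4Z)-3-[3-acetyl-2,6-bis(methoxymethoxy)phenyl]-1-[2,4-bis(methoxymethoxy)-3-[(E)-3-methylbut-1-enyl]phenyl]-7-[2,4-bis(methoxymethoxy)phenyl]-5-methyl-7-(4-methylphenyl)sulfonylhept-4-en-1-one (both C7 configurations)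
Conditions: Rh(acac)(C2H4)2 (3 mol%), (S)-BINAP (3.3 mol%), KOH (0.2 equiv), dioxane/H2O 10:1, 60 °C
Reagents that add atoms: none
Why: Hayashi–Miyaura asymmetric 1,4-addition: the alkenylrhodium formed by transmetalation inserts the (E)-enone, and by the usual quadrant model the (S)-BINAP complex should deliver the alkenyl group to the Si face of the β-carbon to set 3R (the antipodal ligand would be used if the di-ortho-substituted aryl reversed the sense); the Z-alkenyl geometry is transferred with retention.

Step 14
Reactants: 25 the conjugate adduct of step 13; 26 4-(methoxymethoxy)benzaldehyde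
Product: 27 (3R,4Z)-1-[2,4-bis(methoxymethoxy)-3-[(E)-3-methylbut-1-enyl]phenyl]-3-[2,6-bis(methoxymethoxy)-3-[(E)-3-[4-(methoxymethoxy)phenyl]prop-2-enoyl]phenyl]-7-[2,4-bis(methoxymethoxy)phenyl]-5-methyl-7-(4-methylphenyl)sulfonylhept-4-en-1-one
Conditions: KOH, EtOH/THF, rt
Reagents that add atoms: none
Why: Claisen–Schmidt condensation: the methyl ketone should enolise and condense much faster than the hindered β-branched methylene ketone, and E1cB dehydration gives the (E)-chalcone; C3 is not acidic and the sulfone is deprotonated only reversibly.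

Step 15
Reactants: 27 the heptakis(methoxymethyl) ether of step 14
Product: 28 (3R,4Z)-3-[2,6-dihydroxy-3-[(E)-3-(4-hydroxyphenyl)prop-2-enoyl]phenyl]-1-[2,4-dihydroxy-3-[(E)-3-methylbut-1-enyl]phenyl]-7-(2,4-dihydroxyphenyl)-5-methyl-7-(4-methylphenyl)sulfonylhept-4-en-1-one
Conditions: HCl (3 M aq.), MeOH/THF, 45 °C
Reagents that add atoms: none
Why: Acid-catalysed transacetalisation to methanol should remove all seven MOM groups; the benzylic sulfone is stable to acid, unlike an alcohol or ester at that position.

Step 16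
Reactants: 28 the heptaphenol sulfone of step 15
Product: 32 the target, 1-methylcyclohex-1-ene bearing (3S)-[2,6-dihydroxy-3-[(E)-3-(4-hydroxyphenyl)prop-2-enoyl]phenyl], (4R)-[2,4-dihydroxy-3-[(E)-3-methylbut-1-enyl]benzoyl] and (5S)-(2,4-dihydroxyphenyl) (3,4-cis, 4,5-trans), via flavene 29 (not isolated), via quinone methide 30 (not isolated), via bis-aryl ketal 31 (not isolated)
Conditions: PPTS (20 mol%), 4 Å molecular sieves, dioxane, 70 °C; then Cs2CO3 (8 equiv), DMF, 0 °C to rt, high dilution; then H2O, 40 °C; NaH2PO4 work-up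
Reagents that add atoms: water, O
Why: Acid-catalysed hemiketalisation of the C4 ketone by the ring A ortho-hydroxyl (6-exo-trig) and dehydration give 4H-chromene 29 (ring E); carbonate then deprotonates ring C, sulfinate is expelled to give quinone methide 30, and its oxa-diene (O=C–C=C5) adds to the enol ether C4=C(O) in an intramolecular inverse-electron-demand hetero-Diels–Alder reaction that forms C4–C5 and O–C together, closing the cyclohexene (exo at C5) and pyran ring F. The closest known reaction type is the [4+2] cycloaddition of enol ethers with ortho-quinone methides generated by base from arylsulfonylalkyl phenols; a stepwise Michael addition through the para-quinone methide tautomer would lead to the same ketal 31. At C4, because C3 and the enol ether carbon are both members of ring E, the four-atom tether can reach C4 only on the chromene face that carries it, so the new ring is cis-fused to ring E and the aroyl carbon ends up cis to ring A. At C5, ring A is pseudoaxial on C3 in the chair-like transition state and the quinone methide takes the equatorial position to avoid a 1,3-diaxial clash, which places ring C trans to the aroyl group and to ring A. The step needs capture of 30 by the enol ether to outrun its tautomerisation to a dienylphenol and intermolecular addition; the six-membered transition state, the enol ether pushed by the ring B para-phenoxide, dilution and anhydrous base secure this, and carbonate forms no ketone enolate, so no template-free pathway competes. On adding water the ring B para-phenoxide expels the ring A aryloxide from 31, hydroxide adds to the resulting quinone-methide ketal and collapse releases the ring C aryloxide, giving the chelated ketone 32, the stable form in base.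

Compound list
1 | 1-(2,4-dihydroxyphenyl)ethanone | CC(=O)c1ccc(O)cc1O | starting material
2 | 1-(2,4-dihydroxy-3-iodophenyl)ethanone | CC(=O)c1ccc(O)c(I)c1O | intermediate
3 | 1-[3-iodo-2,4-bis(methoxymethoxy)phenyl]ethanone | CC(=O)c1ccc(OCOC)c(I)c1OCOC | intermediate
4 | 3-methylbut-1-yne | CC(C)C#C | starting material
5 | pinacolborane (4,4,5,5-tetramethyl-1,3,2-dioxaborolane) | CC1(C)OBOC1(C)C | starting material
6 | (E)-4,4,5,5-tetramethyl-2-(3-methylbut-1-enyl)-1,3,2-dioxaborolane | CC(C)/C=C/B1OC(C)(C)C(C)(C)O1 | intermediate (not isolated)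
7 | 1-[2,4-bis(methoxymethoxy)-3-[(E)-3-methylbut-1-enyl]phenyl]ethanone (ring B ketone) | CC(=O)c1ccc(OCOC)c(/C=C/C(C)C)c1OCOC | intermediate
8 | 3-acetyl-2,6-bis(methoxymethoxy)benzaldehyde (ring A aldehyde) | CC(=O)c1ccc(OCOC)c(C=O)c1OCOC | intermediate
9 | lithium enolate of 7 | C=C(O[Li])c1ccc(OCOC)c(/C=C/C(C)C)c1OCOC | intermediate (not isolated)
10 | lithium aldolate from 9 and 8 (carbinol carbon racemic) | CC(=O)c1ccc(OCOC)c(C(O[Li])CC(=O)c2ccc(OCOC)c(/C=C/C(C)C)c2OCOC)c1OCOC | intermediate (not isolated)
11 | methanesulfonate of the aldol (racemic) | CC(=O)c1ccc(OCOC)c(C(OS(C)(=O)=O)CC(=O)c2ccc(OCOC)c(/C=C/C(C)C)c2OCOC)c1OCOC | intermediate (not isolated)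
12 | (E)-3-[3-acetyl-2,6-bis(methoxymethoxy)phenyl]-1-[2,4-bis(methoxymethoxy)-3-[(E)-3-methylbut-1-enyl]phenyl]prop-2-en-1-one | CC(=O)c1ccc(OCOC)c(/C=C/C(=O)c2ccc(OCOC)c(/C=C/C(C)C)c2OCOC)c1OCOC | intermediate
13 | 2,4-dihydroxybenzaldehyde | O=Cc1ccc(O)cc1O | starting material
14 | 2,4-bis(methoxymethoxy)benzaldehyde | COCOc1ccc(C=O)c(OCOC)c1 | intermediate
15 | [2,4-bis(methoxymethoxy)phenyl]methanol | COCOc1ccc(CO)c(OCOC)c1 | intermediate
16 | 1-(chloromethyl)-2,4-bis(methoxymethoxy)benzene | COCOc1ccc(CCl)c(OCOC)c1 | intermediate (not isolated)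
17 | 2,4-bis(methoxymethoxy)-1-[(4-methylphenyl)sulfonylmethyl]benzene | COCOc1ccc(CS(=O)(=O)c2ccc(C)cc2)c(OCOC)c1 | intermediate
18 | prop-2-yn-1-ol | C#CCO | starting material
19 | 4-methyl-2,5-dihydro-1,2-oxamagnesole (chelated (Z)-alkenylmagnesium alkoxide) | CC1=C[Mg]OC1 | intermediate (not isolated)
20 | (Z)-3-iodo-2-methylprop-2-en-1-ol | OC/C(C)=C\I | intermediate
21 | (Z)-3-bromo-1-iodo-2-methylprop-1-ene | BrC/C(C)=C\I | intermediate
22 | α-lithio derivative of sulfone 17 | COCOc1ccc(C([Li])S(=O)(=O)c2ccc(C)cc2)c(OCOC)c1 | intermediate (not isolated)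
23 | 1-[(Z)-4-iodo-3-methyl-1-(4-methylphenyl)sulfonylbut-3-enyl]-2,4-bis(methoxymethoxy)benzene (sulfone carbon: both configurations) | COCOc1ccc(C(C/C(C)=C\I)S(=O)(=O)c2ccc(C)cc2)c(OCOC)c1 | intermediate
24 | 2-[(Z)-4-[2,4-bis(methoxymethoxy)phenyl]-2-methyl-4-(4-methylphenyl)sulfonylbut-1-enyl]-4,4,5,5-tetramethyl-1,3,2-dioxaborolane | COCOc1ccc(C(C/C(C)=C\B2OC(C)(C)C(C)(C)O2)S(=O)(=O)c2ccc(C)cc2)c(OCOC)c1 | intermediate
25 | (3R,4Z)-3-[3-acetyl-2,6-bis(methoxymethoxy)phenyl]-1-[2,4-bis(methoxymethoxy)-3-[(E)-3-methylbut-1-enyl]phenyl]-7-[2,4-bis(methoxymethoxy)phenyl]-5-methyl-7-(4-methylphenyl)sulfonylhept-4-en-1-one (C7: both configurations) | CC(C)/C=C/c1c(OCOC)ccc(C(=O)C[C@@H](c2c(OCOC)ccc(C(C)=O)c2OCOC)/C=C(/C)CC(c2ccc(OCOC)cc2OCOC)S(=O)(=O)c2ccc(C)cc2)c1OCOC | intermediate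
26 | 4-(methoxymethoxy)benzaldehyde | COCOc1ccc(C=O)cc1 | starting material
27 | chalcone of 25: as 25 with the acetyl group replaced by (E)-3-[4-(methoxymethoxy)phenyl]prop-2-enoyl | CC(C)/C=C/c1c(OCOC)ccc(C(=O)C[C@@H](c2c(OCOC)ccc(C(=O)/C=C/c3ccc(OCOC)cc3)c2OCOC)/C=C(/C)CC(c2ccc(OCOC)cc2OCOC)S(=O)(=O)c2ccc(C)cc2)c1OCOC | intermediate
28 | (3R,4Z)-3-[2,6-dihydroxy-3-[(E)-3-(4-hydroxyphenyl)prop-2-enoyl]phenyl]-1-[2,4-dihydroxy-3-[(E)-3-methylbut-1-enyl]phenyl]-7-(2,4-dihydroxyphenyl)-5-methyl-7-(4-methylphenyl)sulfonylhept-4-en-1-one (C7: both configurations) | CC(C)/C=C/c1c(O)ccc(C(=O)C[C@@H](c2c(O)ccc(C(=O)/C=C/c3ccc(O)cc3)c2O)/C=C(/C)CC(c2ccc(O)cc2O)S(=O)(=O)c2ccc(C)cc2)c1O | intermediate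
29 | (4S)-2-[2,4-dihydroxy-3-[(E)-3-methylbut-1-enyl]phenyl]-4-[(Z)-4-(2,4-dihydroxyphenyl)-2-methyl-4-(4-methylphenyl)sulfonylbut-1-enyl]-5-hydroxy-6-[(E)-3-(4-hydroxyphenyl)prop-2-enoyl]-4H-chromene (flavene with ring E) | CC(C)/C=C/c1c(O)ccc(C2=C[C@H](/C=C(/C)CC(c3ccc(O)cc3O)S(=O)(=O)c3ccc(C)cc3)c3c(O)c(C(=O)/C=C/c4ccc(O)cc4)ccc3O2)c1O | intermediate (not isolated)
30 | ortho-quinone methide of 29: the sulfone carbon has become an (E)-exocyclic alkylidene on a 3-hydroxycyclohexa-2,4-dien-1-one | CC(C)/C=C/c1c(O)ccc(C2=C[C@H](/C=C(/C)C/C=C3\C=CC(O)=CC3=O)c3c(O)c(C(=O)/C=C/c4ccc(O)cc4)ccc3O2)c1O | intermediate (not isolated)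
31 | bis-aryl ketal of 32: the C4 ketone carbon bonded to the ring A ortho-oxygen (ring E) and the ring C ortho-oxygen (ring F); cyclohexene cis-fused to ring E and trans-fused to ring F | CC1=C[C@@H]2c3c(O)c(C(=O)/C=C/c4ccc(O)cc4)ccc3O[C@]3(c4ccc(O)c(/C=C/C(C)C)c4O)Oc4cc(O)ccc4[C@@H](C1)[C@H]23 | intermediate (not isolated)
32 | target: (3S,4R,5S)-configured 1-methylcyclohex-1-ene with ring A on C3, the ring B aroyl group on C4 and ring C on C5 (CNP0140882.1) | CC1=C[C@H](c2c(O)ccc(C(=O)/C=C/c3ccc(O)cc3)c2O)[C@H](C(=O)c2ccc(O)c(/C=C/C(C)C)c2O)[C@@H](c2ccc(O)cc2O)C1 | target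

Total step count: 16. Longest linear sequence: 9 steps (steps 6, 7, 8, 11, 12, 13, 14, 15, 16).

Steps most likely to fail

Step 16. The quinone methide may tautomerise to a dienylphenol before it is captured, or open-chain ketone may be carried into the basic stage when chromene formation on the free polyphenol is incomplete, so that material is lost. The fallback secures and purifies the template before the trigger. It sets out from 29: the crude flavene would be per-silylated (TBSCl, imidazole, DMF) and purified as the hexakis(tert-butyldimethylsilyl) ether F1. Fluoride (Bu4NF, THF, 0 °C) would then unmask all phenoxides at once under anhydrous, homogeneous conditions, so that sulfinate loss and cycloaddition start from a pure, fully template-bound substrate. This would give ketal 31, where the fallback rejoins the route at the aqueous-base stage of step 16.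

Step 13. Insertion of the di-ortho-substituted β-aryl enone into the alkenylrhodium may be slow, so that protodeboronation of 24 and erosion of facial selectivity take over. The fallback replaces the metal-catalysed carbometalation by a metal-free boronate delivery. It sets out from 24: oxidative removal of the pinacol unit (NaIO4, NH4OAc, acetone/H2O) would give the alkenylboronic acid F2. A BINOL-catalysed asymmetric conjugate alkenylboration of enone 12 would follow (3,3'-bis(pentafluorophenyl)-BINOL of the configuration that favours Si-face delivery, Mg(OtBu)2, toluene, 80 °C). Here the alkenyl group is transferred within a carbonyl-bound boronate complex through a closed chair transition state. The fallback returns to the route at 25.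

Step 4. At the di-ortho-substituted position, reduction of the arylpalladium intermediate by the silane may precede CO insertion and give the deiodinated arene. The fallback builds the formyl carbon in two C–C and C=O operations. It sets out from 3: Suzuki–Miyaura coupling with potassium vinyltrifluoroborate (PdCl2(dppf), K2CO3, THF/H2O, 80 °C) would give the vinylarene F3. Lemieux–Johnson cleavage (OsO4 cat., NaIO4, 2,6-lutidine, dioxane/H2O) would then give aldehyde 8, where it returns to the route.

Further compounds
F1 | step 16 | hexakis(tert-butyldimethylsilyl) ether of flavene 29 | CC(C)/C=C/c1c(O[Si](C)(C)C(C)(C)C)ccc(C2=C[C@H](/C=C(/C)CC(c3ccc(O[Si](C)(C)C(C)(C)C)cc3O[Si](C)(C)C(C)(C)C)S(=O)(=O)c3ccc(C)cc3)c3c(O[Si](C)(C)C(C)(C)C)c(C(=O)/C=C/c4ccc(O[Si](C)(C)C(C)(C)C)cc4)ccc3O2)c1O[Si](C)(C)C(C)(C)C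
F2 | step 13 | [(Z)-4-[2,4-bis(methoxymethoxy)phenyl]-2-methyl-4-(4-methylphenyl)sulfonylbut-1-enyl]boronic acid | COCOc1ccc(C(C/C(C)=C\B(O)O)S(=O)(=O)c2ccc(C)cc2)c(OCOC)c1
F3 | step 4 | 1-[3-ethenyl-2,4-bis(methoxymethoxy)phenyl]ethanone | CC(=O)c1ccc(OCOC)c(C=C)c1OCOC
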